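Ring in the beta run, a closed stirred flask with the same charge as blue, reaches 51.3 % of the charge by 1.00 min and then stays near it, while substrate stays near 31.0 %.

| flask | substrate | remark | time |
|---|---|---|---|
| beta | 2 M | run made earlier |  |
| blue | 2.0 M | everything together in a closed stirred flask, run for 4.0 min | 4.0 min |
| grey | 2.0 M | one stirred flow tank at steady state, fed with the mixture as stated, mean residence time 4.0 min |  |

beta run (percent of the substrate charged)

| time / min | ring / % | substrate / % |
|---|---|---|
| 0.200 | 38.9 | 40.4 |
| 0.333 | 48.1 | 35.5 |
| 0.417 | 48.8 | 34.1 |
| 0.667 | 49.3 | 34.0 |
| 1.00 | 51.3 | 31.0 |
| 1.50 | 50.8 | 33.3 |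
| 2.50 | 48.6 | 31.2 |

(each reading ± 1 percentage point)

- the stated concentrations are those of everything mixed, before any reaction; amounts are the same in each set-up
- the analysis behind the earlier runs scatters by 1 percentage point, standard deviation
- the earlier runs were made in a closed, stirred flask

1. the set-up with the highest amount of ring at the outlet or at the end, in percent of the substrate put in ("none" if the first two lie within 2 percentage points) (blue / grey / none)
2. amount of ring at the outlet or at the end, in percent of the substrate put in, blue
3. amount of ring at the outlet or at the end, in percent of the substrate put in, grey

I freeze the plateau ratio, ring per unit of substrate still present, pooled over the last 3 readings: 1.58. This reading is steady from a time short against 4.0 min, so I treat substrate and ring as a quasi-equilibrium in blue and in grey alike.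

What can still differ is the pool, substrate plus ring, and I take two extremes. If the pool stays frozen, ring in both flasks is the plateau mean, 50.2 %. If the pool keeps draining at the first-order drift between the readings at 1.00 min and 2.50 min, 0.0206 min⁻¹, blue holds 46.3 % and grey 46.4 %. I expect both flasks between these extremes, though that drift rests on two readings. My gap of 0.15 percentage points is less than the margin of 2 points, so I say none.

The forecast differs: it says blue, with ring 49.5 % (46 % to 52 %) in blue and 42 % (33 % to 54 %) in grey, reasoning that "Everything stopping together suggests the active agent dies or is used up".

The simulation gives none, with ring 45.4 % in blue and 44.6 % in grey, both just below my range.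

    substrate ⇌ ring (K = 1.60, k = 0.0938 s⁻¹)
    2 substrate ⇌ open dimer (K = 0.285 L mol⁻¹, k = 0.0926 L mol⁻¹ s⁻¹)
    ring ⇌ isomer of the product (K = 2.20, k = 0.00159 s⁻¹)

In blue at 4.00 min, the plateau ratio times the 29 % of substrate left gives 45.3 % against the 45.4 % of ring present, while isomer of the product has reached 16.6 %. The neighbouring flask is blue read at 10 min; it has 23.4 % of substrate left, so the same ratio gives 36.9 % of ring, and that flask holds 37.1 %.

All runs are calculated on assumed constants, and the scatter is random.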